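## Structural features

The target joins two oxygen heterocycles through one CH2 group: a 2,3,4-trisubstituted oxolane (ring A) and a 2-aryl-3-(hydroxymethyl)-2,3-dihydrobenzofuran (dihydrofuran ring B fused to benzene ring C). The CH2 on oxolane C4 is bonded to C6 of ring C, which also carries OMe at C4. Ring A has three adjacent stereocentres: C2 (R, 3-hydroxy-4-methoxyphenyl), C3 (S, CH2OH) and C4 (S, arylmethyl), with C2/C3 trans and C3/C4 cis. Ring B has two, C2 (S, 4-hydroxy-3-methoxyphenyl) and C3 (R, CH2OH), trans. The two clusters are insulated by the CH2–aryl bond, so neither can direct the other and each must be set in absolute terms. Fragile groups are the two phenols and the two benzylic ring C–O bonds. C2–O1 of ring A is a para-methoxybenzylic ether (ionised by acid, opened by forcing hydrogenolysis). C2–O1 of ring B is a benzyl aryl ether that can open through a quinone methide once its para-phenol is free. The real difficulty is the cis relation of the carbon branches on C3 and C4 of ring A beside a trans C2/C3 pair, which equilibration does not give, and the carbon substituent at C6 of ring C, meta to both oxygens and out of reach of electrophilic substitution. The key step uses the fact that C3 and C4 of ring A are the α- and β-carbons of a butenolide (lactone carbonyl carbon becomes the C3 CH2OH carbon, γ-acetal carbon becomes the benzylic CH2 on C4), while C2–O1–C5 is a carbonyl ylide of an isovanillin-type aldehyde and formaldehyde.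

## Logic of the disconnections

28 to 27: the two phenolic O–CH2Ph bonds are cut. Benzyl ethers survive fluoride, acid, carbenoids, carbonate at 110 °C and hydride, and they are the most easily hydrogenolysed C–O bonds in 27. The demand is that hydrogenolysis stops before the benzylic C2–O1 bonds of rings A and B, so no alkyl benzyl ether and no other C–O bond needing reduction is left for this step.

27 to 26: both CH2OH groups are traced to methyl esters. The ring A ester carbon is the butenolide carbonyl and the ring B ester carbon comes from a diazoacetate, so one hydride reduction unveils both and no alcohol protection is needed. The demand is that the ring A ester, cis to the C4 branch, does not epimerise.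

26 to 23 and 22: the CH2–C6 bond is cut. It is the only bond between the stereo-clusters that carries no stereocentre, and it gives two halves of similar size. Joining a hydrazone carbon to an arylboron leaves no oxygen on that carbon. A union by aryl-metal addition to the aldehyde was set aside: it needs two equivalents of the valuable aryl metal on the lactol, and then reduction of a benzylic lactone C–O bond beside the equally benzylic C2–O1 bonds of rings A and B. The demand is that the diazoalkane is captured by boron faster than it loses nitrogen.

23 to 12 to 11 to 10: the C=N bond, the ester O–CH3 bond and the acetal C–O bond to the auxiliary are cut in turn, leading back to the lactone acetal. The demand is that the aldehyde α-carbon (ring A C4) never meets base: 11 stays in its cyclic lactol form and is esterified under neutral conditions.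

10 to 8 and 4 (through 9): the ring A bonds C2–C3 and C4–C5 are cut together. This removes ring A and all three of its stereocentres at once and leaves a planar ylide and a crystalline chiral butenolide. The demands are regiochemistry (CH2 end to the β-carbon), addition anti to the menthyloxy group, and the aryl group on the convex face.

8 to 7 to 5: the O–CH2Cl bond and the C–Si bond are cut. 7 comes from 5 by reductive C-silylation in one operation. The route through a benzyl silyl ether and an alkyllithium-induced silyl shift was set aside because the ArO–CH2Ph protons and the ring positions of 5-type ethers would compete for the base. The demand is that chloromethylation does not ionise the electron-rich benzylic C–O bond of 7.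

4 to 2 and 3, and 2 to 1: the acetal C–O bond to 3 is cut, then the furanone is traced to the furan aldehyde by oxidative loss of one carbon. 3 is both the resolving group and the later facial control element. The demand is that the (5R) epimer crystallises while the epimers equilibrate.

22 to 21: the C–B bond is cut to a C–Br bond, bought with the arene. The demand is a borylation mild enough for the trans ester.

21 to 19 (through 20): the ring B bond C2–C3 is cut to a diazoacetate and an ether-activated benzylic CH2. The carbenoid insertion sets C2 under catalyst control and C3 is then relaxed to trans. The demand is enantiocontrol by the catalyst on a doubly ortho-substituted aryl carbenoid.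

19 to 18 to 16 and 17: the C=N2 bond and the benzylic O–C bond are cut. The ether is made under neutral conditions because 16 lactonises and C-alkylates under base.

16 to 15 to 13: one aryl O–CH3 bond and the aryl CH2–CO2Me carbon are traced back. The two methoxy groups of 15 are homotopic, so a single cleavage gives one phenol. The aldehyde 13 already carries the 1,2,3,5 pattern with bromine meta to both oxygens.

## Other disconnections considered

Alternative 1: The cut runs through ring C. Heating cyclobutenone A2, which already carries ring A, with siloxyalkyne A3 should give resorcinol monosilyl ether A1, forming the arene bonds C3a–C7a, C7–C7a and C4–C5 (benzofuran numbering). The sequence is four-electron ring opening to a vinylketene, [2+2] addition to the ynol ether, a second ring opening and six-electron closure.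
- In its favour: the 1,2,3,5 pattern with the carbon branch meta to both oxygens arises by construction; no halogenated arene and no late C(sp3)–C(sp2) coupling are needed; the conditions are neutral and thermal; the reaction type is known.
- Against it here: the step makes no stereocentre. The three centres of ring A must already be in A2 and the two side-chain centres in A3, so the hardest problem, the 3,4-cis oxolane, is only moved. A3 is a sensitive, α-branched ynol ether. After the annulation, ring B must still be closed by displacement at a para-alkoxybenzylic carbinol with clean inversion, the silyl ether must be exchanged for methyl, and four benzyl ethers (two of them alkyl) must be hydrogenolysed beside the benzylic ring ethers.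
- Comparison: on the arene pattern and on key-step risk this alternative is the better plan, and it is equal in convergence. On stereochemistry the chosen cycloaddition is stronger, since it creates ring A with three centres in one step. On step economy the alternative is weaker, both before the key step (two chiral fragments) and after it.

Alternative 2: The cut is C3–C3a of ring B, traced to the C4–C4a bond of flavanone A5. PhI(OAc)2 with H2SO4 in trimethyl orthoformate should contract the pyranone by a 1,2-shift of the aryl ring from C4 to C3, giving trans ester A4.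
- In its favour: the reaction is known for flavanones; it gives ring B trans with C3 at the ester level; C2 is carried over from A5; and A5 is only two condensation steps from simple aromatic building blocks. For ring B this is shorter than steps 8 to 12 of the chosen route, a point on which the alternative is better.
- Against it here: (2S)-flavanones lose configuration easily by retro-oxa-Michael ring opening, and the strongly acidic conditions invite this. A 5,7-dioxygenated flavanone is not easy to obtain as one enantiomer. The electron-rich aryl group needs acyl protection against the oxidant, and migration of the wrong group or dehydrogenation can compete. The C6 handle is a benzyl ether that must be removed and activated before any C–C coupling. Ring A is not addressed at all.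
- Comparison: both plans rely on the trans preference at C3 of ring B, so they are equal there. The alternative is better in step count for ring B but weaker in enantiocontrol. It could replace part of the ring B branch, but not the key step, since the cis-3,4 oxolane stays unsolved.

Alternative 3: The cut is C3–C4 of ring A. Cp2TiCl (trivalent titanium, from Cp2TiCl2 and zinc dust) should open the terminal epoxide of A7 to a secondary β-titanoxy radical, which cyclises 5-exo onto the cinnamyl alkene. The benzylic radical is reduced and protonated, giving A6.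
- In its favour: the reaction type is established for furano-lignans. It delivers ring A with the C3 CH2OH and the C4 arylmethyl group at their final oxidation level, so only debenzylation follows, against five steps after the key step in the chosen plan. The two halves are joined by simple O-alkylation. On key-step risk and on post-key-step economy the alternative is better.
- Against it here: the C3/C4 relation is set kinetically in a radical transition state, where 3,4-cis is only a preference, whereas the chosen cycloaddition enforces it by ring fusion. The C2 centre of A7 must come from a separate enantioselective synthesis, and its electron-rich benzylic alkoxide must be allylated without scrambling. The ring B half must first be extended by a three-carbon allylic unit, which lengthens the longest branch. Titanium is stoichiometric, and an alkyl benzyl ether must be hydrogenolysed at the end.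
- Comparison: mechanistically it is a stepwise radical closure against a concerted two-bond annulation. The chosen plan is stronger on relative and absolute stereocontrol of ring A and on the length of the longest branch; the alternative is stronger on precedent and on the end game.

Key step: step 5

Remark: 13 and 17 are taken as catalogue compounds, and the (R)-tert-leucinate dirhodium catalyst of step 12 is assumed to give the (2S) ether carbon; its antipode would be used if the sense proves opposite.

## Route

Step 1
Reactants: 1 furfural
Product: 2 5-hydroxyfuran-2(5H)-one (racemic)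
Conditions: O2, hν (visible), rose bengal (cat.), MeOH, rt
Reagents that add atoms: oxygen, O=O
Why: Dye-sensitised singlet-oxygen [4+2] addition to the furan gives an endoperoxide that methanol solvolyses with loss of the formyl carbon, leaving the γ-hydroxybutenolide; the hemiacetal centre is labile and not controlled.

Step 2
Reactants: 2 5-hydroxyfuran-2(5H)-one; 3 (1R,2S,5R)-(−)-menthol
Product: 4 (5R)-5-{[(1R,2S,5R)-2-isopropyl-5-methylcyclohexyl]oxy}furan-2(5H)-one
Conditions: (1S)-(+)-10-camphorsulfonic acid (cat.), toluene, reflux (Dean–Stark); crystallisation from hexane, mother liquor re-equilibrated with acid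
Reagents that add atoms: none
Why: Acid-catalysed acetalisation of the pseudo-acid gives both C5 epimers, which interconvert under acid while the (5R) epimer crystallises (crystallisation-induced asymmetric transformation), so C5 is set by the menthyl group.

Step 3
Reactants: 5 3-(benzyloxy)-4-methoxybenzaldehyde
Product: 7 [3-(benzyloxy)-4-methoxyphenyl](trimethylsilyl)methanol (racemic), via C,O-bis(trimethylsilyl) adduct 6 (not isolated)
Conditions: Mg turnings, Me3SiCl, DMF, 0 °C to rt; then citric acid, MeOH, 0 °C
Reagents that add atoms: chlorotrimethylsilane, C[Si](C)(C)Cl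
Why: Magnesium-promoted reductive silylation of an aromatic aldehyde (O-silylated ketyl, second electron transfer, C-silylation of the α-siloxybenzyl anion) gives 6, and mild acid methanolysis cleaves only the O–Si bond. No alkyllithium is used, so the ArO–CH2Ph protons are not at risk; the new centre is racemic and is erased later in the ylide.

Step 4
Reactants: 7 [3-(benzyloxy)-4-methoxyphenyl](trimethylsilyl)methanol
Product: 8 chloromethyl [3-(benzyloxy)-4-methoxyphenyl](trimethylsilyl)methyl ether (racemic)
Conditions: (CH2O)n, Me3SiCl, CH2Cl2, 0 °C to rt; used crude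
Reagents that add atoms: paraformaldehyde (formaldehyde unit), C=O; chlorotrimethylsilane, C[Si](C)(C)Cl
Why: Chloromethylation of an alcohol (hemiformal, then chloride substitution through the oxocarbenium ion), the known route to chloromethyl α-silylbenzyl ethers; low temperature and the bulky α-silyl group are relied on to keep the benzylic C–O bond from ionising.

Step 5
Reactants: 8 chloromethyl [3-(benzyloxy)-4-methoxyphenyl](trimethylsilyl)methyl ether; 4 (5R)-5-menthyloxyfuran-2(5H)-one
Product: 10 (1R,3aR,4R,6aS)-4-[3-(benzyloxy)-4-methoxyphenyl]-1-{[(1R,2S,5R)-menthyl]oxy}tetrahydro-1H,3H-furo[3,4-c]furan-3-one (cis-fused; aryl on the convex face), via carbonyl ylide 9 (not isolated)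
Conditions: CsF (dried), MeCN, rt; 8 (excess) added slowly
Reagents that add atoms: none
Why: Proposed new method: fluoride attacks silicon of 8 and chloride is expelled across oxygen (1,3-elimination), releasing carbonyl ylide 9 (ArCH=O(+)–CH2(−)), a 4π dipole that adds to the electron-poor C3=C4 bond of 4 in one concerted, suprafacial [3+2] step; the closest known reactions are the same fluoride-triggered ylide generation with capture by acrylates, fumarates or maleimides, and the additions of azomethine ylides and diazoalkanes to 5-menthyloxyfuranone. Ring A is closed by this two-bond annulation, which makes oxolane C2–C3 and C4–C5 together and can only give a cis-fused bicycle. C3 and C4 of ring A are set cis by the suprafacial addition to the ring alkene, and in the absolute sense by approach anti to the menthyloxy group on C5 of 4. C2 is set by the exo transition state, which keeps the aryl group on the convex face, away from the lactone. Regiochemistry is the selectivity that is least secured: the unsubstituted ylide carbon has the larger HOMO coefficient and should bond to the β-carbon, which has the larger LUMO coefficient, and the bulkier benzylic end is then kept away from the carbon next to the acetal centre. The racemic centre of 8 is erased in the planar ylide, and slow addition of 8 keeps the ylide concentration low so that capture by 4 competes with its collapse to the epoxide.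

Step 6
Reactants: 10 cis-fused menthyloxy lactone acetal
Product: 11 (3aR,4R,6aS)-4-[3-(benzyloxy)-4-methoxyphenyl]-1-hydroxytetrahydro-1H,3H-furo[3,4-c]furan-3-one (lactol; both anomers)
Conditions: 2 M aq HCl, THF, 50 °C
Reagents that add atoms: water, O
Why: Acid hydrolysis of the acyloxy alkyl acetal releases the auxiliary and leaves the pseudo-acid, which stays as the cis-fused lactol, so the aldehyde α-carbon (ring A C4) is not open to enolisation. Reversible ionisation at benzylic C2, if it occurs, can only return the aryl group to the convex face.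

Step 7
Reactants: 11 cis-fused lactol
Product: 12 methyl (2R,3R,4S)-2-[3-(benzyloxy)-4-methoxyphenyl]-4-formyloxolane-3-carboxylate
Conditions: Me3SiCHN2 (1 equiv), toluene–MeOH, 0 °C; used at once
Reagents that add atoms: (trimethylsilyl)diazomethane, C[Si](C)(C)C=[N+]=[N-]
Why: Diazoalkane esterification traps the open aldehyde-acid tautomer of the pseudo-acid as the normal methyl ester under neutral conditions, so the 3,4-cis aldehyde ester is formed without base.

Step 8
Reactants: 13 4-bromo-2,6-dimethoxybenzaldehyde
Product: 15 methyl (4-bromo-2,6-dimethoxyphenyl)acetate, via ketene dithioacetal S-oxide 14 (not isolated)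
Conditions: MeS(O)CH2SMe, benzyltrimethylammonium hydroxide (cat.), THF, reflux; then HCl, MeOH, reflux
Reagents that add atoms: methyl (methylsulfinyl)methyl sulfide, CSCS(C)=O; methanol, CO
Why: Knoevenagel-type condensation with the formaldehyde dithioacetal S-oxide followed by acid methanolysis (Ogura–Tsuchihashi homologation) turns an aromatic aldehyde into the arylacetic ester; the aryl bromide and both methoxy groups are inert.

Step 9
Reactants: 15 methyl (4-bromo-2,6-dimethoxyphenyl)acetate
Product: 16 methyl (4-bromo-2-hydroxy-6-methoxyphenyl)acetate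
Conditions: BBr3 (1.1 equiv), CH2Cl2, −78 to −20 °C; then MeOH, reflux
Reagents that add atoms: none
Why: Lewis-acid cleavage of an aryl methyl ether; the two methoxy groups are homotopic, so the first cleavage gives one phenol and the aryloxyboron intermediate is deactivated toward a second. The methanol quench returns any lactonised or ester-cleaved material to the hydroxy methyl ester.

Step 10
Reactants: 16 methyl (4-bromo-2-hydroxy-6-methoxyphenyl)acetate; 17 [4-(benzyloxy)-3-methoxyphenyl]methanol
Product: 18 methyl (2-{[4-(benzyloxy)-3-methoxyphenyl]methoxy}-4-bromo-6-methoxyphenyl)acetate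
Conditions: PPh3, DIAD, THF, 0 °C to rt
Reagents that add atoms: none
Why: Mitsunobu etherification of a phenol with a primary benzylic alcohol under neutral conditions, which avoids base-induced lactonisation of 16 to the acidic benzofuranone and its C-alkylation.

Step 11
Reactants: 18 aryl ether ester
Product: 19 methyl (2-{[4-(benzyloxy)-3-methoxyphenyl]methoxy}-4-bromo-6-methoxyphenyl)(diazo)acetate
Conditions: 4-acetamidobenzenesulfonyl azide, DBU, MeCN, 0 °C to rt
Reagents that add atoms: 4-acetamidobenzenesulfonyl azide, CC(=O)Nc1ccc(cc1)S(=O)(=O)N=[N+]=[N-]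
Why: Regitz diazo transfer to the benzylic, ester-activated CH2 of an arylacetate.

Step 12
Reactants: 19 aryl diazoacetate
Product: 21 methyl (2S,3S)-2-[4-(benzyloxy)-3-methoxyphenyl]-6-bromo-4-methoxy-2,3-dihydro-1-benzofuran-3-carboxylate (trans), via cis ester 20 (not isolated)
Conditions: Rh2(R-PTTL)4 [dirhodium tetrakis(N-phthaloyl-(R)-tert-leucinate)] (cat.), toluene, −60 °C; then NaOMe, MeOH, rt
Reagents that add atoms: none
Why: Intramolecular 1,5 C–H insertion of the rhodium carbenoid into the ether-activated, electron-rich benzylic CH2 closes ring B and gives the cis ester, with the chiral carboxylate ligands setting C2. Methoxide then epimerises the acidic C3 (benzylic and α to the ester) to the more stable trans ester, so the catalyst-set C2 dictates both centres.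

Step 13
Reactants: 21 trans bromo ester
Product: 22 {(2S,3S)-2-[4-(benzyloxy)-3-methoxyphenyl]-4-methoxy-3-(methoxycarbonyl)-2,3-dihydro-1-benzofuran-6-yl}boronic acid
Conditions: B2(OH)4, KOAc, XPhos, chloro(2-dicyclohexylphosphino-2′,4′,6′-triisopropylbiphenyl)[2-(2′-aminobiphenyl)]palladium (second-generation XPhos precatalyst, cat.), MeOH, 60 °C
Reagents that add atoms: tetrahydroxydiboron, OB(O)B(O)O
Why: Palladium-catalysed Miyaura-type borylation of the aryl bromide with tetrahydroxydiboron gives the free boronic acid directly; the weak acetate base leaves the trans ester untouched.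

Step 14
Reactants: 12 methyl (2R,3R,4S)-4-formyl-2-aryloxolane-3-carboxylate
Product: 23 methyl (2R,3R,4R)-2-[3-(benzyloxy)-4-methoxyphenyl]-4-{(E)-[2-(4-methylbenzenesulfonyl)hydrazinylidene]methyl}oxolane-3-carboxylate
Conditions: TsNHNH2, MeOH, rt
Reagents that add atoms: 4-methylbenzenesulfonohydrazide, Cc1ccc(cc1)S(=O)(=O)NN
Why: Condensation of the aldehyde with the sulfonyl hydrazide gives the (E)-hydrazone under neutral conditions and removes the epimerisable aldehyde; the geometry keeps the sulfonamide nitrogen away from the neighbouring ester.

Step 15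
Reactants: 23 tosylhydrazone; 22 arylboronic acid
Product: 26 methyl (2S,3S)-2-[4-(benzyloxy)-3-methoxyphenyl]-6-{[(3S,4R,5R)-5-[3-(benzyloxy)-4-methoxyphenyl]-4-(methoxycarbonyl)oxolan-3-yl]methyl}-4-methoxy-2,3-dihydro-1-benzofuran-3-carboxylate, via diazoalkane 24 (not isolated), via benzylic boronic acid 25 (not isolated)
Conditions: K2CO3, 1,4-dioxane, 110 °C
Reagents that add atoms: none
Why: Barluenga reductive coupling: carbonate converts the sulfonylhydrazone into the diazoalkane (Bamford–Stevens), which adds to boron; 1,2-aryl shift with loss of nitrogen and protodeboronation then give the CH2–aryl bond with no oxygen on that carbon. No stereocentre is formed, and the centres of rings A and B are not acidic enough for carbonate.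

Step 16
Reactants: 26 coupled diester
Product: 27 [(2S,3R)-2-[4-(benzyloxy)-3-methoxyphenyl]-6-{[(3S,4S,5R)-5-[3-(benzyloxy)-4-methoxyphenyl]-4-(hydroxymethyl)oxolan-3-yl]methyl}-4-methoxy-2,3-dihydro-1-benzofuran-3-yl]methanol
Conditions: LiAlH4, THF, 0 °C to rt
Reagents that add atoms: none
Why: Hydride reduction of both methyl esters gives the two primary alcohols in one operation; hydride delivery is faster than enolisation, so the cis C3/C4 relation of ring A and the trans relation of ring B are kept.

Step 17
Reactants: 27 di-O-benzyl diol
Product: 28 [(2S,3R)-2-(4-hydroxy-3-methoxyphenyl)-6-{[(3S,4S,5R)-4-(hydroxymethyl)-5-(3-hydroxy-4-methoxyphenyl)oxolan-3-yl]methyl}-4-methoxy-2,3-dihydro-1-benzofuran-3-yl]methanol (CNP0242386.1)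
Conditions: H2 (1 atm), 10% Pd/C, EtOAc–MeOH, rt; stopped after two equivalents of H2
Reagents that add atoms: none
Why: Catalytic hydrogenolysis of the two aryl benzyl ethers, the most labile benzylic C–O bonds present; under neutral conditions and with no alkyl benzyl ether to wait for, the benzylic ring C–O bonds of rings A and B should stay intact.

## Compound list

1 | furfural (furan-2-carbaldehyde) | O=Cc1ccco1 | starting material
2 | 5-hydroxyfuran-2(5H)-one (racemic) | O=C1C=CC(O)O1 | intermediate
3 | (1R,2S,5R)-(−)-menthol | CC(C)[C@@H]1CC[C@@H](C)C[C@H]1O | starting material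
4 | (5R)-5-{[(1R,2S,5R)-2-isopropyl-5-methylcyclohexyl]oxy}furan-2(5H)-one | O=C1C=C[C@H](O[C@@H]2C[C@H](C)CC[C@H]2C(C)C)O1 | intermediate
5 | 3-(benzyloxy)-4-methoxybenzaldehyde | COc1ccc(C=O)cc1OCc1ccccc1 | starting material
6 | {[3-(benzyloxy)-4-methoxyphenyl](trimethylsilyl)methoxy}trimethylsilane (racemic; not isolated) | COc1ccc(C(O[Si](C)(C)C)[Si](C)(C)C)cc1OCc1ccccc1 | intermediate
7 | [3-(benzyloxy)-4-methoxyphenyl](trimethylsilyl)methanol (racemic) | COc1ccc(C(O)[Si](C)(C)C)cc1OCc1ccccc1 | intermediate
8 | chloromethyl [3-(benzyloxy)-4-methoxyphenyl](trimethylsilyl)methyl ether (racemic) | COc1ccc(C(OCCl)[Si](C)(C)C)cc1OCc1ccccc1 | intermediate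
9 | carbonyl ylide of 3-(benzyloxy)-4-methoxybenzaldehyde and formaldehyde (not isolated) | COc1ccc(C=[O+][CH2-])cc1OCc1ccccc1 | intermediate
10 | (1R,3aR,4R,6aS)-4-[3-(benzyloxy)-4-methoxyphenyl]-1-{[(1R,2S,5R)-menthyl]oxy}tetrahydro-1H,3H-furo[3,4-c]furan-3-one | COc1ccc([C@@H]2OC[C@@H]3[C@H]2C(=O)O[C@H]3O[C@@H]2C[C@H](C)CC[C@H]2C(C)C)cc1OCc1ccccc1 | intermediate
11 | (3aR,4R,6aS)-4-[3-(benzyloxy)-4-methoxyphenyl]-1-hydroxytetrahydro-1H,3H-furo[3,4-c]furan-3-one (both anomers) | COc1ccc([C@@H]2OC[C@@H]3[C@H]2C(=O)OC3O)cc1OCc1ccccc1 | intermediate
12 | methyl (2R,3R,4S)-2-[3-(benzyloxy)-4-methoxyphenyl]-4-formyloxolane-3-carboxylate | COc1ccc([C@@H]2OC[C@@H](C=O)[C@H]2C(=O)OC)cc1OCc1ccccc1 | intermediate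
13 | 4-bromo-2,6-dimethoxybenzaldehyde | COc1cc(Br)cc(OC)c1C=O | starting material
14 | 5-bromo-1,3-dimethoxy-2-[2-(methylsulfanyl)-2-(methylsulfinyl)ethenyl]benzene (not isolated) | COc1cc(Br)cc(OC)c1C=C(SC)S(C)=O | intermediate
15 | methyl (4-bromo-2,6-dimethoxyphenyl)acetate | COC(=O)Cc1c(OC)cc(Br)cc1OC | intermediate
16 | methyl (4-bromo-2-hydroxy-6-methoxyphenyl)acetate | COC(=O)Cc1c(O)cc(Br)cc1OC | intermediate
17 | [4-(benzyloxy)-3-methoxyphenyl]methanol | COc1cc(CO)ccc1OCc1ccccc1 | starting material
18 | methyl (2-{[4-(benzyloxy)-3-methoxyphenyl]methoxy}-4-bromo-6-methoxyphenyl)acetate | COC(=O)Cc1c(OC)cc(Br)cc1OCc1ccc(OCc2ccccc2)c(OC)c1 | intermediate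
19 | methyl (2-{[4-(benzyloxy)-3-methoxyphenyl]methoxy}-4-bromo-6-methoxyphenyl)(diazo)acetate | COC(=O)C(=[N+]=[N-])c1c(OC)cc(Br)cc1OCc1ccc(OCc2ccccc2)c(OC)c1 | intermediate
20 | methyl (2S,3R)-2-[4-(benzyloxy)-3-methoxyphenyl]-6-bromo-4-methoxy-2,3-dihydro-1-benzofuran-3-carboxylate (cis; not isolated) | Brc1cc(OC)c2c(c1)O[C@H](c1ccc(OCc3ccccc3)c(OC)c1)[C@@H]2C(=O)OC | intermediate
21 | methyl (2S,3S)-2-[4-(benzyloxy)-3-methoxyphenyl]-6-bromo-4-methoxy-2,3-dihydro-1-benzofuran-3-carboxylate (trans) | Brc1cc(OC)c2c(c1)O[C@H](c1ccc(OCc3ccccc3)c(OC)c1)[C@H]2C(=O)OC | intermediate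
22 | {(2S,3S)-2-[4-(benzyloxy)-3-methoxyphenyl]-4-methoxy-3-(methoxycarbonyl)-2,3-dihydro-1-benzofuran-6-yl}boronic acid | OB(O)c1cc(OC)c2c(c1)O[C@H](c1ccc(OCc3ccccc3)c(OC)c1)[C@H]2C(=O)OC | intermediate
23 | methyl (2R,3R,4R)-2-[3-(benzyloxy)-4-methoxyphenyl]-4-{(E)-[2-(4-methylbenzenesulfonyl)hydrazinylidene]methyl}oxolane-3-carboxylate | COc1ccc([C@@H]2OC[C@@H](/C=N/NS(=O)(=O)c3ccc(C)cc3)[C@H]2C(=O)OC)cc1OCc1ccccc1 | intermediate
24 | methyl (2R,3R,4R)-2-[3-(benzyloxy)-4-methoxyphenyl]-4-(diazomethyl)oxolane-3-carboxylate (not isolated) | COc1ccc([C@@H]2OC[C@@H](C=[N+]=[N-])[C@H]2C(=O)OC)cc1OCc1ccccc1 | intermediate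
25 | benzylic boronic acid from 24 and 22, epimers at the boron-bearing carbon (not isolated) | COc1ccc([C@@H]2OC[C@@H](C(B(O)O)c3cc(OC)c4c(c3)O[C@H](c3ccc(OCc5ccccc5)c(OC)c3)[C@H]4C(=O)OC)[C@H]2C(=O)OC)cc1OCc1ccccc1 | intermediate
26 | methyl (2S,3S)-2-[4-(benzyloxy)-3-methoxyphenyl]-6-{[(3S,4R,5R)-5-[3-(benzyloxy)-4-methoxyphenyl]-4-(methoxycarbonyl)oxolan-3-yl]methyl}-4-methoxy-2,3-dihydro-1-benzofuran-3-carboxylate | COc1ccc([C@@H]2OC[C@@H](Cc3cc(OC)c4c(c3)O[C@H](c3ccc(OCc5ccccc5)c(OC)c3)[C@H]4C(=O)OC)[C@H]2C(=O)OC)cc1OCc1ccccc1 | intermediate
27 | [(2S,3R)-2-[4-(benzyloxy)-3-methoxyphenyl]-6-{[(3S,4S,5R)-5-[3-(benzyloxy)-4-methoxyphenyl]-4-(hydroxymethyl)oxolan-3-yl]methyl}-4-methoxy-2,3-dihydro-1-benzofuran-3-yl]methanol | COc1ccc([C@@H]2OC[C@@H](Cc3cc(OC)c4c(c3)O[C@H](c3ccc(OCc5ccccc5)c(OC)c3)[C@H]4CO)[C@H]2CO)cc1OCc1ccccc1 | intermediate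
28 | [(2S,3R)-2-(4-hydroxy-3-methoxyphenyl)-6-{[(3S,4S,5R)-4-(hydroxymethyl)-5-(3-hydroxy-4-methoxyphenyl)oxolan-3-yl]methyl}-4-methoxy-2,3-dihydro-1-benzofuran-3-yl]methanol | COc1ccc([C@@H]2OC[C@@H](Cc3cc(OC)c4c(c3)O[C@H](c3ccc(O)c(OC)c3)[C@H]4CO)[C@H]2CO)cc1O | target

## Step count and least certain steps

Total: 17 steps. Longest linear sequence: 9 steps; the three branches are equally long (from 13: steps 8 to 13, 15, 16, 17; from 1: steps 1, 2, 5, 6, 7, 14 to 17; from 5: steps 3 to 7, 14 to 17).

Step 5 (key step). What may go wrong:
- reversed regiochemistry, with the benzylic ylide end bonding to the β-carbon;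
- poor exo/endo selectivity at C2;
- collapse of the ylide (closure to the epoxide, fragmentation) before capture by a hindered and only moderately electron-poor butenolide;
- fluoride-induced epimerisation at the acetal carbon of 4, which would erode facial control.

Fallback with known chemistry, setting out from 4 and returning at 10:
- Benzophenone-sensitised photochemical addition of methanol to 4 should place a hydroxymethyl group on the β-carbon anti to the menthyloxy group, giving (4S,5R)-4-(hydroxymethyl)-5-menthyloxydihydrofuran-2(3H)-one F1.
- F1 would be etherified under La(OTf)3 catalysis with 3-(benzyloxy)-4-methoxybenzyl trichloroacetimidate F2 (from commercial 3-(benzyloxy)-4-methoxybenzyl alcohol, Cl3CCN and DBU) to give benzylic ether F3.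
- Trifluoroacetylation of the lactone enolate (LiHMDS, CF3CO2CH2CF3) would give the 3-trifluoroacetyl lactone F4, and deacylative diazo transfer (MsN3, Et3N) the 3-diazo lactone F5.
- Rh2(OAc)4 should then effect 1,5 C–H insertion into the ether-activated benzylic CH2. This forms the C2–C3 bond of ring A with obligatory cis fusion and gives 10. An aryl group delivered to the concave face would be moved to the convex face by acid equilibration at the benzylic carbon.

Step 15. What may go wrong:
- 1,2-hydrogen shift in the diazoalkane or carbene, with loss of the C4 centre, outrunning capture by boron;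
- slow reaction of the α-branched hydrazone, giving time for base-induced epimerisation next to the ester.

Fallback, setting out from 12 and 21 and returning at 26:
- NaBH4 (MeOH, −40 °C, acetic acid quench) would reduce 12 to the hydroxy ester methyl (2R,3R,4R)-2-[3-(benzyloxy)-4-methoxyphenyl]-4-(hydroxymethyl)oxolane-3-carboxylate F6, kept cold because it can lactonise.
- I2, PPh3 and imidazole would give the iodide F7.
- Nickel-catalysed reductive cross-electrophile coupling of F7 with aryl bromide 21 (NiI2, 4,4′-di-tert-butyl-2,2′-bipyridine, zinc dust, NaI, DMPU, 60 °C) should form the same CH2–aryl bond and give 26 without the borylation of step 13.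

Step 12. What may go wrong: insufficient enantiocontrol, because two ortho substituents twist the aryl carbenoid out of the geometry of the known substrates, or competing insertion into the methoxy C–H bonds.

Fallback, setting out from 19 and returning at 21:
- 19 would be cyclised with achiral Rh2(OAc)4 and epimerised with NaOMe to the racemic trans ester F8.
- LiOH would give the racemic acid F9.
- Crystallisation of the (R)-1-phenylethylammonium salt F10 (the antipodal amine if the other diastereomeric salt is the one that crystallises) and acidification would give the (2S,3S) acid F11.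
- Me3SiCHN2 returns 21.

Step 4. What may go wrong: HCl formed during chloromethylation may ionise the para-alkoxybenzylic C–O bond (substitution by chloride, loss of silicon) faster than the oxygen is alkylated.

Fallback, setting out from 7 and returning at 8: Me2S and dibenzoyl peroxide (MeCN, 0 °C) would give the methylthiomethyl ether F12 under non-acidic conditions, and SO2Cl2 (CH2Cl2, −78 °C) would convert it into 8.

Step 3. What may go wrong: pinacol coupling of the silylated ketyl radical of this electron-rich aldehyde may outrun the second electron transfer.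

Fallback, setting out from 5 and returning at 7:
- Propane-1,3-dithiol with BF3·OEt2 would give the dithiane F13; its C2–H is far more acidic than the ArO–CH2Ph protons.
- n-BuLi and Me3SiCl would give the 2-silyl dithiane F14.
- MeI and CaCO3 in aqueous MeCN would unmask the aroylsilane F15.
- NaBH4 would reduce F15 to 7.

## Further compounds

F1 | step 5 | (4S,5R)-4-(hydroxymethyl)-5-{[(1R,2S,5R)-menthyl]oxy}dihydrofuran-2(3H)-one | OC[C@@H]1CC(=O)O[C@H]1O[C@@H]1C[C@H](C)CC[C@H]1C(C)C
F2 | step 5 | 3-(benzyloxy)-4-methoxybenzyl 2,2,2-trichloroacetimidate | COc1ccc(COC(=N)C(Cl)(Cl)Cl)cc1OCc1ccccc1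
F3 | step 5 | (4S,5R)-4-({[3-(benzyloxy)-4-methoxyphenyl]methoxy}methyl)-5-{[(1R,2S,5R)-menthyl]oxy}dihydrofuran-2(3H)-one | COc1ccc(COC[C@@H]2CC(=O)O[C@H]2O[C@@H]2C[C@H](C)CC[C@H]2C(C)C)cc1OCc1ccccc1
F4 | step 5 | 3-(trifluoroacetyl) derivative of F3 (epimers at C3; not isolated) | COc1ccc(COC[C@@H]2C(C(=O)C(F)(F)F)C(=O)O[C@H]2O[C@@H]2C[C@H](C)CC[C@H]2C(C)C)cc1OCc1ccccc1
F5 | step 5 | (4S,5R)-3-diazo-4-({[3-(benzyloxy)-4-methoxyphenyl]methoxy}methyl)-5-{[(1R,2S,5R)-menthyl]oxy}dihydrofuran-2(3H)-one | COc1ccc(COC[C@@H]2C(=[N+]=[N-])C(=O)O[C@H]2O[C@@H]2C[C@H](C)CC[C@H]2C(C)C)cc1OCc1ccccc1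
F6 | step 15 | methyl (2R,3R,4R)-2-[3-(benzyloxy)-4-methoxyphenyl]-4-(hydroxymethyl)oxolane-3-carboxylate | COc1ccc([C@@H]2OC[C@@H](CO)[C@H]2C(=O)OC)cc1OCc1ccccc1
F7 | step 15 | methyl (2R,3R,4S)-2-[3-(benzyloxy)-4-methoxyphenyl]-4-(iodomethyl)oxolane-3-carboxylate | COc1ccc([C@@H]2OC[C@@H](CI)[C@H]2C(=O)OC)cc1OCc1ccccc1
F8 | step 12 | racemic trans methyl 2-[4-(benzyloxy)-3-methoxyphenyl]-6-bromo-4-methoxy-2,3-dihydro-1-benzofuran-3-carboxylate (both enantiomers) | Brc1cc(OC)c2c(c1)O[C@H](c1ccc(OCc3ccccc3)c(OC)c1)[C@H]2C(=O)OC.Brc1cc(OC)c2c(c1)O[C@@H](c1ccc(OCc3ccccc3)c(OC)c1)[C@@H]2C(=O)OC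
F9 | step 12 | racemic trans 2-[4-(benzyloxy)-3-methoxyphenyl]-6-bromo-4-methoxy-2,3-dihydro-1-benzofuran-3-carboxylic acid (both enantiomers) | Brc1cc(OC)c2c(c1)O[C@H](c1ccc(OCc3ccccc3)c(OC)c1)[C@H]2C(=O)O.Brc1cc(OC)c2c(c1)O[C@@H](c1ccc(OCc3ccccc3)c(OC)c1)[C@@H]2C(=O)O
F10 | step 12 | (R)-1-phenylethylammonium (2S,3S)-2-[4-(benzyloxy)-3-methoxyphenyl]-6-bromo-4-methoxy-2,3-dihydro-1-benzofuran-3-carboxylate | Brc1cc(OC)c2c(c1)O[C@H](c1ccc(OCc3ccccc3)c(OC)c1)[C@H]2C(=O)[O-].C[C@@H]([NH3+])c1ccccc1
F11 | step 12 | (2S,3S)-2-[4-(benzyloxy)-3-methoxyphenyl]-6-bromo-4-methoxy-2,3-dihydro-1-benzofuran-3-carboxylic acid | Brc1cc(OC)c2c(c1)O[C@H](c1ccc(OCc3ccccc3)c(OC)c1)[C@H]2C(=O)O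
F12 | step 4 | {[3-(benzyloxy)-4-methoxyphenyl][(methylsulfanyl)methoxy]methyl}trimethylsilane (racemic) | COc1ccc(C(OCSC)[Si](C)(C)C)cc1OCc1ccccc1
F13 | step 3 | 2-[3-(benzyloxy)-4-methoxyphenyl]-1,3-dithiane | COc1ccc(C2SCCCS2)cc1OCc1ccccc1
F14 | step 3 | {2-[3-(benzyloxy)-4-methoxyphenyl]-1,3-dithian-2-yl}trimethylsilane | COc1ccc(C2([Si](C)(C)C)SCCCS2)cc1OCc1ccccc1
F15 | step 3 | [3-(benzyloxy)-4-methoxyphenyl](trimethylsilyl)methanone | COc1ccc(C(=O)[Si](C)(C)C)cc1OCc1ccccc1
A1 | alternative 1 | 2,5-disubstituted 3-(triisopropylsilyloxy)phenol carrying ring A on C5 and the protected side chain on C2 | COc1ccc([C@@H]2OC[C@@H](Cc3cc(O)c([C@H](COCc4ccccc4)[C@@H](O[Si](CC)(CC)CC)c4ccc(OCc5ccccc5)c(OC)c4)c(O[Si](C(C)C)(C(C)C)C(C)C)c3)[C@H]2COCc2ccccc2)cc1OCc1ccccc1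
A2 | alternative 1 | 3-{[(3S,4S,5R)-5-[3-(benzyloxy)-4-methoxyphenyl]-4-[(benzyloxy)methyl]oxolan-3-yl]methyl}cyclobut-2-en-1-one | COc1ccc([C@@H]2OC[C@@H](CC3=CC(=O)C3)[C@H]2COCc2ccccc2)cc1OCc1ccccc1
A3 | alternative 1 | triisopropylsilyl ynol ether of the protected C3–C2 side chain (4-aryl-3-[(benzyloxy)methyl]-4-(triethylsilyloxy)but-1-ynyl silyl ether) | CC(C)[Si](OC#C[C@H](COCc1ccccc1)[C@@H](O[Si](CC)(CC)CC)c1ccc(OCc2ccccc2)c(OC)c1)(C(C)C)C(C)C
A4 | alternative 2 | methyl trans-(2S,3S)-6-(benzyloxy)-4-methoxy-2-[3-methoxy-4-(pivaloyloxy)phenyl]-2,3-dihydro-1-benzofuran-3-carboxylate | c1ccccc1COc1cc(OC)c2c(c1)O[C@H](c1ccc(OC(=O)C(C)(C)C)c(OC)c1)[C@H]2C(=O)OC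
A5 | alternative 2 | (2S)-7-(benzyloxy)-5-methoxy-2-[3-methoxy-4-(pivaloyloxy)phenyl]chroman-4-one | c1ccccc1COc1cc(OC)c2c(c1)O[C@H](c1ccc(OC(=O)C(C)(C)C)c(OC)c1)CC2=O
A6 | alternative 3 | tri-O-benzyl target with the ring A C3 hydroxymethyl group free | COc1ccc([C@@H]2OC[C@@H](Cc3cc(OC)c4c(c3)O[C@H](c3ccc(OCc5ccccc5)c(OC)c3)[C@H]4COCc3ccccc3)[C@H]2CO)cc1OCc1ccccc1
A7 | alternative 3 | epoxy cinnamyl ether: (S)-[3-(benzyloxy)-4-methoxyphenyl](oxiran-2-yl)methyl (E)-3-aryl-allyl ether of the protected ring B half (either epoxide epimer) | COc1ccc([C@H](OC/C=C/c2cc(OC)c3c(c2)O[C@H](c2ccc(OCc4ccccc4)c(OC)c2)[C@H]3COCc2ccccc2)C2CO2)cc1OCc1ccccc1
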